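**Retrosynthetic overview**

1. The last C–C bond joins C1 of syringyl ring C to C2 of the 3,7-dioxabicyclo[3.3.0]octane core (C2 and C6 carry the aryl rings, O3 and O7 are the ring oxygens, C1 and C5 the fusion carbons). It is made by a nickel-electrocatalysed decarboxylative radical cyclization–arylation that first forms C8–C1 and so closes the O7 ring in the same operation.
2. The feature that allows this: C8 is an O7–CH2 carbon, so it can be an alkoxymethyl radical released from an alkoxyacetic ester. C1=C2–O3 can be a cyclic enol ether (2,3-dihydrofuran) whose capture at C1 leaves an α-oxy radical at C2, and the cis-fused bicycle then offers only its convex face to the aryl group.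
3. The radical precursor is a 3-substituted 2,3-dihydrofuran, made by Evans syn aldol (sets C5 and C6), O–H insertion (O7–C8), auxiliary removal, alkene cleavage to a lactol and dehydration. The aryl partner is the iodide of ring C carrying units A and B.
4. Each erythro arylglycerol β-aryl ether is made by Mitsunobu inversion on a silylated methyl glycerate (C8), Weinreb ketone synthesis with an aryl Grignard reagent, and chelation-controlled Zn(BH4)2 reduction (C7). One Weinreb amide serves both ring C and ring D.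
5. Ring order: all benzene rings are bought; the O3 ring (dihydrofuran) is formed in steps 15–16, the O7 ring in step 26; global desilylation is last.

Key step: step 26

Remark: glycerol carbons are C7 (benzylic), C8 and C9; unit A is the outer and unit B the inner arylglycerol of the long arm, unit E the arylglycerol on ring D; TBS = tert-butyldimethylsilyl, TIPS = triisopropylsilyl; ArDE = 4-{[(1S,2R)-1,3-bis(TBS-oxy)-1-[3-methoxy-4-(TIPS-oxy)phenyl]propan-2-yl]oxy}-3,5-dimethoxyphenyl and ArAB = 3-methoxy-4-{[(1R,2S)-1,3-bis(TBS-oxy)-1-[3-methoxy-4-(TIPS-oxy)phenyl]propan-2-yl]oxy}phenyl; both enantiomers of methyl glycerate and 4-iodo-2-methoxyphenol are assumed to be purchasable, Zn(BH4)2 is used as a stock solution in Et2O, and Grignard reagent 9 is prepared once as a titrated THF solution that supplies two later steps.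

**Route**

Step 1
Reactants: 1 methyl (S)-2,3-dihydroxypropanoate
Product: 2 methyl (S)-3-(TBS-oxy)-2-hydroxypropanoate
Conditions: TBSCl (1.05 equiv), imidazole, CH2Cl2, 0 °C
Reagents that add atoms: tert-butyldimethylsilyl chloride, CC(C)(C)[Si](C)(C)Cl
Why: Silyl ether formation should occur at the primary hydroxyl much faster than at the secondary α-hydroxyl, and the stereocentre is not touched.

Step 2
Reactants: 3 2,6-dimethoxyphenol
Product: 4 4-iodo-2,6-dimethoxyphenol
Conditions: I2, NaHCO3, THF/H2O, 0 °C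
Reagents that add atoms: iodine, II
Why: Electrophilic aromatic iodination of the phenoxide should go para to the oxygen, the only open position activated by O−, since both ortho positions carry methoxy groups.

Step 3
Reactants: 4 4-iodo-2,6-dimethoxyphenol; 2 methyl (S)-3-(TBS-oxy)-2-hydroxypropanoate
Product: 5 methyl (R)-3-(TBS-oxy)-2-(4-iodo-2,6-dimethoxyphenoxy)propanoate
Conditions: PPh3, DIAD, THF, 0 °C → rt
Reagents that add atoms: none
Why: Mitsunobu etherification displaces the activated α-hydroxy ester by the phenoxide in an SN2 step, so C2 is inverted from S to R; this carbon becomes C8 of unit E and of unit B.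

Step 4
Reactants: 5 methyl (R)-3-(TBS-oxy)-2-(4-iodo-2,6-dimethoxyphenoxy)propanoate
Product: 6 (R)-3-(TBS-oxy)-2-(4-iodo-2,6-dimethoxyphenoxy)-N-methoxy-N-methylpropanamide
Conditions: MeNHOMe·HCl, AlMe3, CH2Cl2, 0 °C → rt
Reagents that add atoms: N,O-dimethylhydroxylamine hydrochloride, CNOC.Cl
Why: Weinreb amide formation by aminolysis of the ester with the aluminium amide is not basic enough to epimerize the α-aryloxy centre and leaves the aryl iodide and silyl ether alone.

Step 5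
Reactants: 7 4-bromo-2-methoxyphenol
Product: 8 (4-bromo-2-methoxyphenoxy)triisopropylsilane
Conditions: TIPSCl, imidazole, DMF, rt
Reagents that add atoms: triisopropylsilyl chloride, CC(C)[Si](Cl)(C(C)C)C(C)C
Why: Standard silylation of a phenol gives a TIPS ether that tolerates Grignard formation and the later organometallic steps.

Step 6
Reactants: 8 (4-bromo-2-methoxyphenoxy)triisopropylsilane
Product: 9 [3-methoxy-4-(TIPS-oxy)phenyl]magnesium bromide (titrated THF solution, kept under argon)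
Conditions: Mg turnings, THF, 45 °C; titrate, store under Ar
Reagents that add atoms: magnesium, [Mg]
Why: Grignard reagent formation by insertion of magnesium into the aryl C–Br bond; the TIPS ether and the methoxy group are inert to it, and the solution should keep long enough to serve both ketone syntheses.

Step 7
Reactants: 6 (R)-3-(TBS-oxy)-2-(4-iodo-2,6-dimethoxyphenoxy)-N-methoxy-N-methylpropanamide; 9 [3-methoxy-4-(TIPS-oxy)phenyl]magnesium bromide
Product: 10 (R)-3-(TBS-oxy)-2-(4-iodo-2,6-dimethoxyphenoxy)-1-[3-methoxy-4-(TIPS-oxy)phenyl]propan-1-one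
Conditions: 9 (THF solution, 1.2 equiv), THF, −20 → 0 °C; aq. NH4Cl
Reagents that add atoms: none
Why: Weinreb ketone synthesis: the aryl Grignard reagent adds once to give a stable magnesium chelate that releases the ketone only on work-up, which avoids over-addition and enolization of the α-aryloxy centre, and an arylmagnesium halide should not exchange with the aryl iodide at this temperature.

Step 8
Reactants: 10 (R)-3-(TBS-oxy)-2-(4-iodo-2,6-dimethoxyphenoxy)-1-[3-methoxy-4-(TIPS-oxy)phenyl]propan-1-one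
Product: 11 (1S,2R)-3-(TBS-oxy)-2-(4-iodo-2,6-dimethoxyphenoxy)-1-[3-methoxy-4-(TIPS-oxy)phenyl]propan-1-ol (erythro)
Conditions: Zn(BH4)2, Et2O, −30 → 0 °C
Reagents that add atoms: none
Why: Chelation-controlled (Cram chelate) reduction: zinc bridges the carbonyl oxygen and the aryloxy oxygen and hydride arrives from the face opposite the CH2OTBS group, which should give the 1,2-anti (erythro) alcohol, 1S next to 2R.

Step 9
Reactants: 11 (1S,2R)-3-(TBS-oxy)-2-(4-iodo-2,6-dimethoxyphenoxy)-1-[3-methoxy-4-(TIPS-oxy)phenyl]propan-1-ol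
Product: 12 5-iodo-1,3-dimethoxy-2-{[(1S,2R)-1,3-bis(TBS-oxy)-1-[3-methoxy-4-(TIPS-oxy)phenyl]propan-2-yl]oxy}benzene (ArDE–I)
Conditions: TBSOTf, 2,6-lutidine, CH2Cl2, −78 → 0 °C
Reagents that add atoms: tert-butyldimethylsilyl triflate, CC(C)(C)[Si](C)(C)OS(=O)(=O)C(F)(F)F
Why: Silylation of the hindered secondary benzylic alcohol with the silyl triflate and a hindered base is a standard protection that does not ionize the benzylic position.

Step 10
Reactants: 12 ArDE–I
Product: 14 4-{[(1S,2R)-1,3-bis(TBS-oxy)-1-[3-methoxy-4-(TIPS-oxy)phenyl]propan-2-yl]oxy}-3,5-dimethoxybenzaldehyde (ArDE–CHO), via arylmagnesium chloride 13 (not isolated)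
Conditions: iPrMgCl·LiCl, THF, 0 °C → rt; DMF, 0 °C → rt; aq. NH4Cl
Reagents that add atoms: isopropylmagnesium chloride–lithium chloride, CC(C)[Mg]Cl.[Li+].[Cl-] (Mg and Cl enter 13 only); N,N-dimethylformamide, CN(C)C=O
Why: Iodine–magnesium exchange followed by formylation with DMF (Bouveault aldehyde synthesis) converts the aryl iodide into the aldehyde while silyl and aryl ethers stay inert.

Step 11
Reactants: 15 (R)-4-benzyloxazolidin-2-one; 16 pent-4-enoyl chloride
Product: 17 (R)-4-benzyl-3-(pent-4-enoyl)oxazolidin-2-one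
Conditions: n-BuLi, THF, −78 °C; then 16, −78 → 0 °C
Reagents that add atoms: none
Why: N-Acylation of the lithiated oxazolidinone with an acid chloride is the standard way to load the auxiliary.

Step 12
Reactants: 17 (R)-4-benzyl-3-(pent-4-enoyl)oxazolidin-2-one; 14 ArDE–CHO
Product: 19 (R)-4-benzyl-3-{(2R)-2-[(R)-hydroxy(ArDE)methyl]pent-4-enoyl}oxazolidin-2-one, via Z boron enolate 18 (not isolated)
Conditions: 17, Bu2BOTf, iPr2NEt, CH2Cl2, −78 → 0 °C; then 14, −78 → 0 °C; pH 7 buffer, MeOH, H2O2, 0 °C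
Reagents that add atoms: dibutylboron triflate, CCCCB(CCCC)OS(=O)(=O)C(F)(F)F (enters 18 only)
Why: Evans syn aldol reaction: the Z boron enolate reacts through a closed Zimmerman–Traxler transition state on the face away from the benzyl group of the (R)-auxiliary, which sets the 2R centre and the R carbinol centre (later C5 and C6 of the core, aryl group and C4 anti).

Step 13
Reactants: 19 (R)-4-benzyl-3-{(2R)-2-[(R)-hydroxy(ArDE)methyl]pent-4-enoyl}oxazolidin-2-one
Product: 20 ethyl 2-{(R)-(ArDE)[(2R)-1-[(R)-4-benzyl-2-oxooxazolidin-3-yl]-1-oxopent-4-en-2-yl]methoxy}acetate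
Conditions: ethyl diazoacetate (slow addition), Rh2(OAc)4 (1 mol %), CH2Cl2, rt
Reagents that add atoms: ethyl diazoacetate, CCOC(=O)C=[N+]=[N-]
Why: Rhodium carbenoid O–H insertion alkylates the hindered, base-sensitive aldol hydroxyl under neutral conditions, so no retro-aldol cleavage is expected; insertion into O–H should outrun cyclopropanation of the unactivated terminal alkene, and the carbinol configuration is retained.

Step 14
Reactants: 20 ethyl 2-{(R)-(ArDE)[(2R)-1-[(R)-4-benzyl-2-oxooxazolidin-3-yl]-1-oxopent-4-en-2-yl]methoxy}acetate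
Product: 21 ethyl 2-{[(1R,2S)-1-(ArDE)-2-(hydroxymethyl)pent-4-en-1-yl]oxy}acetate
Conditions: NaBH4, THF/H2O (4:1), 0 °C
Reagents that add atoms: none
Why: Borohydride reduction of the N-acyloxazolidinone releases the auxiliary and the primary alcohol; the imide is much more electrophilic than the ethyl ester, which should survive at 0 °C if the reaction is stopped when the imide is consumed.

Step 15
Reactants: 21 ethyl 2-{[(1R,2S)-1-(ArDE)-2-(hydroxymethyl)pent-4-en-1-yl]oxy}acetate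
Product: 23 ethyl 2-{(R)-(ArDE)[(3S)-5-hydroxyoxolan-3-yl]methoxy}acetate (anomer mixture), via hydroxy aldehyde 22 (not isolated)
Conditions: OsO4 (2 mol %), NaIO4, 2,6-lutidine, dioxane/H2O (3:1), rt
Reagents that add atoms: sodium periodate, [Na+].[O-]I(=O)(=O)=O
Why: Lemieux–Johnson oxidation cleaves the terminal alkene to the aldehyde, which should be trapped at once by the only free hydroxyl as the five-membered lactol.

Step 16
Reactants: 23 ethyl 2-{(R)-(ArDE)[(3S)-5-hydroxyoxolan-3-yl]methoxy}acetate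
Product: 25 ethyl 2-{(R)-(ArDE)[(3S)-2,3-dihydrofuran-3-yl]methoxy}acetate, via anomeric mesylate 24 (not isolated)
Conditions: MsCl, Et3N, CH2Cl2, −40 °C → rt, then 40 °C
Reagents that add atoms: methanesulfonyl chloride, CS(=O)(=O)Cl (enters 24 only)
Why: Mesylation of the lactol and amine-induced elimination, the usual glycal-type dehydration of a 2-deoxy lactol, gives the 2,3-dihydrofuran (the O3 ring) without acid.

Step 17
Reactants: 25 ethyl 2-{(R)-(ArDE)[(3S)-2,3-dihydrofuran-3-yl]methoxy}acetate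
Product: 27 1,3-dioxoisoindolin-2-yl 2-{(R)-(ArDE)[(3S)-2,3-dihydrofuran-3-yl]methoxy}acetate, via lithium carboxylate 26 (not isolated)
Conditions: LiOH·H2O (1.05 equiv), THF/H2O, 0 °C; evaporate; then N-hydroxyphthalimide, EDC·HCl, CH2Cl2/DMF, 0 °C → rt
Reagents that add atoms: lithium hydroxide, [Li+].[OH-] (enters 26); N-hydroxyphthalimide, O=C1c2ccccc2C(=O)N1O
Why: Brief cold saponification of the activated alkoxyacetate and carbodiimide esterification of the carboxylate salt should give the redox-active ester without leaving the acid-sensitive enol ether in contact with a free carboxylic acid.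

Step 18
Reactants: 28 methyl (R)-2,3-dihydroxypropanoate
Product: 29 methyl (R)-3-(TBS-oxy)-2-hydroxypropanoate
Conditions: TBSCl (1.05 equiv), imidazole, CH2Cl2, 0 °C
Reagents that add atoms: tert-butyldimethylsilyl chloride, CC(C)(C)[Si](C)(C)Cl
Why: Selective silyl ether formation at the primary hydroxyl, as in step 1.

Step 19
Reactants: 30 4-iodo-2-methoxyphenol; 29 methyl (R)-3-(TBS-oxy)-2-hydroxypropanoate
Product: 31 methyl (S)-3-(TBS-oxy)-2-(4-iodo-2-methoxyphenoxy)propanoate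
Conditions: PPh3, DIAD, THF, 0 °C → rt
Reagents that add atoms: none
Why: Mitsunobu etherification with SN2 inversion turns the R hydroxy ester into the S aryl ether, which becomes C8 of unit A.

Step 20
Reactants: 31 methyl (S)-3-(TBS-oxy)-2-(4-iodo-2-methoxyphenoxy)propanoate
Product: 32 (S)-3-(TBS-oxy)-2-(4-iodo-2-methoxyphenoxy)-N-methoxy-N-methylpropanamide
Conditions: MeNHOMe·HCl, AlMe3, CH2Cl2, 0 °C → rt
Reagents that add atoms: N,O-dimethylhydroxylamine hydrochloride, CNOC.Cl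
Why: Weinreb amide formation with the aluminium amide, as in step 4, without epimerization.

Step 21
Reactants: 32 (S)-3-(TBS-oxy)-2-(4-iodo-2-methoxyphenoxy)-N-methoxy-N-methylpropanamide; 9 [3-methoxy-4-(TIPS-oxy)phenyl]magnesium bromide
Product: 33 (S)-3-(TBS-oxy)-2-(4-iodo-2-methoxyphenoxy)-1-[3-methoxy-4-(TIPS-oxy)phenyl]propan-1-one
Conditions: 9 (THF solution, 1.2 equiv), THF, −20 → 0 °C; aq. NH4Cl
Reagents that add atoms: none
Why: Weinreb ketone synthesis, as in step 7; the aryl iodide of ring B should not exchange with the arylmagnesium bromide.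

Step 22
Reactants: 33 (S)-3-(TBS-oxy)-2-(4-iodo-2-methoxyphenoxy)-1-[3-methoxy-4-(TIPS-oxy)phenyl]propan-1-one
Product: 34 (1R,2S)-3-(TBS-oxy)-2-(4-iodo-2-methoxyphenoxy)-1-[3-methoxy-4-(TIPS-oxy)phenyl]propan-1-ol (erythro)
Conditions: Zn(BH4)2, Et2O, −30 → 0 °C
Reagents that add atoms: none
Why: Chelation-controlled reduction through the zinc chelate of the ketone and the guaiacyl ether oxygen should give the anti (erythro) alcohol, 1R next to 2S.

Step 23
Reactants: 34 (1R,2S)-3-(TBS-oxy)-2-(4-iodo-2-methoxyphenoxy)-1-[3-methoxy-4-(TIPS-oxy)phenyl]propan-1-ol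
Product: 35 4-iodo-2-methoxy-1-{[(1R,2S)-1,3-bis(TBS-oxy)-1-[3-methoxy-4-(TIPS-oxy)phenyl]propan-2-yl]oxy}benzene (ArAB–I)
Conditions: TBSOTf, 2,6-lutidine, CH2Cl2, −78 → 0 °C
Reagents that add atoms: tert-butyldimethylsilyl triflate, CC(C)(C)[Si](C)(C)OS(=O)(=O)C(F)(F)F
Why: Standard silylation of the secondary benzylic alcohol, needed before the aryl iodide is turned into an organomagnesium reagent.

Step 24
Reactants: 35 ArAB–I; 6 (R)-3-(TBS-oxy)-2-(4-iodo-2,6-dimethoxyphenoxy)-N-methoxy-N-methylpropanamide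
Product: 37 (R)-3-(TBS-oxy)-2-(4-iodo-2,6-dimethoxyphenoxy)-1-(ArAB)propan-1-one, via arylmagnesium chloride 36 (not isolated)
Conditions: 35, iPrMgCl·LiCl (0.98 equiv), THF, 0 °C → rt; then 6, −20 → 0 °C; aq. NH4Cl
Reagents that add atoms: isopropylmagnesium chloride–lithium chloride, CC(C)[Mg]Cl.[Li+].[Cl-] (Mg and Cl enter 36 only)
Why: Iodine–magnesium exchange and Weinreb ketone synthesis join units A–B to the ring C piece; with no excess of the alkyl Grignard reagent, the arylmagnesium chloride should add to the amide faster than it exchanges with the aryl iodide of 6.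

Step 25
Reactants: 37 (R)-3-(TBS-oxy)-2-(4-iodo-2,6-dimethoxyphenoxy)-1-(ArAB)propan-1-one
Product: 38 (1S,2R)-3-(TBS-oxy)-2-(4-iodo-2,6-dimethoxyphenoxy)-1-(ArAB)propan-1-ol (erythro; aryl iodide of ring C with units A and B)
Conditions: Zn(BH4)2, Et2O, −30 → 0 °C
Reagents that add atoms: none
Why: Chelation-controlled reduction as in step 8 should give the anti (erythro) alcohol, 1S next to 2R; this hydroxyl is left free because the nickel step tolerates alcohols.

Step 26
Reactants: 27 1,3-dioxoisoindolin-2-yl 2-{(R)-(ArDE)[(3S)-2,3-dihydrofuran-3-yl]methoxy}acetate; 38 aryl iodide of ring C with units A and B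
Product: 41 hepta-silylated target (TBS on O7 and O9 of units A and E and on O9 of unit B; TIPS on both phenols), via alkoxymethyl radical 39 (not isolated), via bicyclic C2 radical 40 (not isolated)
Conditions: NiCl2·6H2O (10 mol %), 2,2'-bipyridine (12 mol %), AgNO3 (0.3 equiv), LiCl, NMP, Mg anode, RVC cathode, constant current, rt; 38 (1.5 equiv), 27 added slowly
Reagents that add atoms: none
Why: Proposed new method: reduction of 27 at the silver-coated cathode (or by low-valent nickel) expels phthalimide and CO2 and leaves alkoxymethyl radical 39, which attacks C1 of the dihydrofuran in a 5-exo-trig closure (C8–C1 bond, O7 ring) to give the α-alkoxy radical 40 at C2; 40 is captured by the aryl nickel iodide of divalent nickel formed from 38 and zerovalent nickel, and reductive elimination from trivalent nickel makes the C2–aryl bond. The closest known reaction types are nickel-catalysed decarboxylative arylation of α-oxy redox-active esters with aryl halides and nickel-catalysed radical cyclization–arylation of alkene-tethered alkyl radicals, but the relay through a cyclic enol ether to an α-oxy radical before arylation has no precedent. The ring fusion can only be cis because the three-atom tether C6–O7–C8 is anchored at C5 of a five-membered ring, so C5 dictates C1. At C2 the aryl group is delivered to the convex face of the V-shaped bicycle, anti to the C1–C8 bond, which gives the exo (2R) aryl group of the target, while the exo aryl group at C6 is already in place, set by the syn aldol of step 12. The step needs ring closure to outrun nickel capture of 39 and C–C coupling to outrun reduction or β-hydride loss at C2: the first is served by the fast 5-exo closure of an alkoxymethyl radical onto an alkene held three atoms away, by generation of the radical at the electrode away from the dilute nickel catalyst and by slow addition of 27, the second by the nucleophilic, stabilised character of 40 and by the analogy with 1,2-trans-selective nickel arylation of anomeric radicals. 6-endo attack at C2 and loss of formaldehyde from 39 should both be slower than the 5-exo closure.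

Step 27
Reactants: 41 hepta-silylated target
Product: 42 target CNP0316493.2
Conditions: Bu4NF, AcOH (1:1), THF, 0 °C → rt
Reagents that add atoms: none
Why: Fluoride-mediated cleavage of the five TBS and two TIPS ethers, buffered with acetic acid, should free all hydroxyl groups without exposing the β-aryl ethers, benzylic alcohols or benzylic ring ethers to strong base or acid, so no stereocentre is at risk.

**Compound list**

1 | methyl (S)-2,3-dihydroxypropanoate | COC(=O)[C@@H](O)CO | starting material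
2 | methyl (S)-3-(TBS-oxy)-2-hydroxypropanoate | COC(=O)[C@@H](O)CO[Si](C)(C)C(C)(C)C | intermediate
3 | 2,6-dimethoxyphenol | COc1cccc(OC)c1O | starting material
4 | 4-iodo-2,6-dimethoxyphenol | COc1cc(I)cc(OC)c1O | intermediate
5 | methyl (R)-3-(TBS-oxy)-2-(4-iodo-2,6-dimethoxyphenoxy)propanoate | COc1cc(I)cc(OC)c1O[C@H](CO[Si](C)(C)C(C)(C)C)C(=O)OC | intermediate
6 | (R)-3-(TBS-oxy)-2-(4-iodo-2,6-dimethoxyphenoxy)-N-methoxy-N-methylpropanamide | COc1cc(I)cc(OC)c1O[C@H](CO[Si](C)(C)C(C)(C)C)C(=O)N(C)OC | intermediate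
7 | 4-bromo-2-methoxyphenol | COc1cc(Br)ccc1O | starting material
8 | (4-bromo-2-methoxyphenoxy)triisopropylsilane | COc1cc(Br)ccc1O[Si](C(C)C)(C(C)C)C(C)C | intermediate
9 | [3-methoxy-4-(TIPS-oxy)phenyl]magnesium bromide, kept as a titrated THF solution | COc1cc([Mg]Br)ccc1O[Si](C(C)C)(C(C)C)C(C)C | intermediate
10 | (R)-3-(TBS-oxy)-2-(4-iodo-2,6-dimethoxyphenoxy)-1-[3-methoxy-4-(TIPS-oxy)phenyl]propan-1-one | COc1cc(I)cc(OC)c1O[C@H](CO[Si](C)(C)C(C)(C)C)C(=O)c1ccc(O[Si](C(C)C)(C(C)C)C(C)C)c(OC)c1 | intermediate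
11 | (1S,2R)-3-(TBS-oxy)-2-(4-iodo-2,6-dimethoxyphenoxy)-1-[3-methoxy-4-(TIPS-oxy)phenyl]propan-1-ol | COc1cc(I)cc(OC)c1O[C@H](CO[Si](C)(C)C(C)(C)C)[C@@H](O)c1ccc(O[Si](C(C)C)(C(C)C)C(C)C)c(OC)c1 | intermediate
12 | 5-iodo-1,3-dimethoxy-2-{[(1S,2R)-1,3-bis(TBS-oxy)-1-[3-methoxy-4-(TIPS-oxy)phenyl]propan-2-yl]oxy}benzene (ArDE–I) | COc1cc(I)cc(OC)c1O[C@H](CO[Si](C)(C)C(C)(C)C)[C@@H](O[Si](C)(C)C(C)(C)C)c1ccc(O[Si](C(C)C)(C(C)C)C(C)C)c(OC)c1 | intermediate
13 | ArDE–MgCl, the arylmagnesium chloride from 12 | COc1cc([Mg]Cl)cc(OC)c1O[C@H](CO[Si](C)(C)C(C)(C)C)[C@@H](O[Si](C)(C)C(C)(C)C)c1ccc(O[Si](C(C)C)(C(C)C)C(C)C)c(OC)c1 | intermediate (not isolated)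
14 | 4-{[(1S,2R)-1,3-bis(TBS-oxy)-1-[3-methoxy-4-(TIPS-oxy)phenyl]propan-2-yl]oxy}-3,5-dimethoxybenzaldehyde (ArDE–CHO) | COc1cc(C=O)cc(OC)c1O[C@H](CO[Si](C)(C)C(C)(C)C)[C@@H](O[Si](C)(C)C(C)(C)C)c1ccc(O[Si](C(C)C)(C(C)C)C(C)C)c(OC)c1 | intermediate
15 | (R)-4-benzyloxazolidin-2-one | O=C1N[C@H](Cc2ccccc2)CO1 | starting material
16 | pent-4-enoyl chloride | C=CCCC(=O)Cl | starting material
17 | (R)-4-benzyl-3-(pent-4-enoyl)oxazolidin-2-one | C=CCCC(=O)N1[C@H](Cc2ccccc2)COC1=O | intermediate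
18 | Z dibutylboron enolate of 17 | C=CC/C=C(\OB(CCCC)CCCC)N1[C@H](Cc2ccccc2)COC1=O | intermediate (not isolated)
19 | (R)-4-benzyl-3-{(2R)-2-[(R)-hydroxy(ArDE)methyl]pent-4-enoyl}oxazolidin-2-one | C=CC[C@@H](C(=O)N1[C@H](Cc2ccccc2)COC1=O)[C@@H](O)c1cc(OC)c(O[C@H](CO[Si](C)(C)C(C)(C)C)[C@@H](O[Si](C)(C)C(C)(C)C)c2ccc(O[Si](C(C)C)(C(C)C)C(C)C)c(OC)c2)c(OC)c1 | intermediate
20 | ethyl 2-{(R)-(ArDE)[(2R)-1-[(R)-4-benzyl-2-oxooxazolidin-3-yl]-1-oxopent-4-en-2-yl]methoxy}acetate | C=CC[C@@H](C(=O)N1[C@H](Cc2ccccc2)COC1=O)[C@@H](OCC(=O)OCC)c1cc(OC)c(O[C@H](CO[Si](C)(C)C(C)(C)C)[C@@H](O[Si](C)(C)C(C)(C)C)c2ccc(O[Si](C(C)C)(C(C)C)C(C)C)c(OC)c2)c(OC)c1 | intermediate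
21 | ethyl 2-{[(1R,2S)-1-(ArDE)-2-(hydroxymethyl)pent-4-en-1-yl]oxy}acetate | C=CC[C@@H](CO)[C@@H](OCC(=O)OCC)c1cc(OC)c(O[C@H](CO[Si](C)(C)C(C)(C)C)[C@@H](O[Si](C)(C)C(C)(C)C)c2ccc(O[Si](C(C)C)(C(C)C)C(C)C)c(OC)c2)c(OC)c1 | intermediate
22 | ethyl 2-{[(1R,2S)-1-(ArDE)-2-(hydroxymethyl)-4-oxobutyl]oxy}acetate | O=CC[C@@H](CO)[C@@H](OCC(=O)OCC)c1cc(OC)c(O[C@H](CO[Si](C)(C)C(C)(C)C)[C@@H](O[Si](C)(C)C(C)(C)C)c2ccc(O[Si](C(C)C)(C(C)C)C(C)C)c(OC)c2)c(OC)c1 | intermediate (not isolated)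
23 | ethyl 2-{(R)-(ArDE)[(3S)-5-hydroxyoxolan-3-yl]methoxy}acetate, anomer mixture | OC1C[C@@H](CO1)[C@@H](OCC(=O)OCC)c1cc(OC)c(O[C@H](CO[Si](C)(C)C(C)(C)C)[C@@H](O[Si](C)(C)C(C)(C)C)c2ccc(O[Si](C(C)C)(C(C)C)C(C)C)c(OC)c2)c(OC)c1 | intermediate
24 | anomeric methanesulfonate of 23 | CS(=O)(=O)OC1C[C@@H](CO1)[C@@H](OCC(=O)OCC)c1cc(OC)c(O[C@H](CO[Si](C)(C)C(C)(C)C)[C@@H](O[Si](C)(C)C(C)(C)C)c2ccc(O[Si](C(C)C)(C(C)C)C(C)C)c(OC)c2)c(OC)c1 | intermediate (not isolated)
25 | ethyl 2-{(R)-(ArDE)[(3S)-2,3-dihydrofuran-3-yl]methoxy}acetate | C1=C[C@@H](CO1)[C@@H](OCC(=O)OCC)c1cc(OC)c(O[C@H](CO[Si](C)(C)C(C)(C)C)[C@@H](O[Si](C)(C)C(C)(C)C)c2ccc(O[Si](C(C)C)(C(C)C)C(C)C)c(OC)c2)c(OC)c1 | intermediate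
26 | lithium 2-{(R)-(ArDE)[(3S)-2,3-dihydrofuran-3-yl]methoxy}acetate | C1=C[C@@H](CO1)[C@@H](OCC(=O)[O-])c1cc(OC)c(O[C@H](CO[Si](C)(C)C(C)(C)C)[C@@H](O[Si](C)(C)C(C)(C)C)c2ccc(O[Si](C(C)C)(C(C)C)C(C)C)c(OC)c2)c(OC)c1.[Li+] | intermediate (not isolated)
27 | 1,3-dioxoisoindolin-2-yl 2-{(R)-(ArDE)[(3S)-2,3-dihydrofuran-3-yl]methoxy}acetate | C1=C[C@@H](CO1)[C@@H](OCC(=O)ON1C(=O)c2ccccc2C1=O)c1cc(OC)c(O[C@H](CO[Si](C)(C)C(C)(C)C)[C@@H](O[Si](C)(C)C(C)(C)C)c2ccc(O[Si](C(C)C)(C(C)C)C(C)C)c(OC)c2)c(OC)c1 | intermediate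
28 | methyl (R)-2,3-dihydroxypropanoate | COC(=O)[C@H](O)CO | starting material
29 | methyl (R)-3-(TBS-oxy)-2-hydroxypropanoate | COC(=O)[C@H](O)CO[Si](C)(C)C(C)(C)C | intermediate
30 | 4-iodo-2-methoxyphenol | COc1cc(I)ccc1O | starting material
31 | methyl (S)-3-(TBS-oxy)-2-(4-iodo-2-methoxyphenoxy)propanoate | COC(=O)[C@H](CO[Si](C)(C)C(C)(C)C)Oc1ccc(I)cc1OC | intermediate
32 | (S)-3-(TBS-oxy)-2-(4-iodo-2-methoxyphenoxy)-N-methoxy-N-methylpropanamide | CON(C)C(=O)[C@H](CO[Si](C)(C)C(C)(C)C)Oc1ccc(I)cc1OC | intermediate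
33 | (S)-3-(TBS-oxy)-2-(4-iodo-2-methoxyphenoxy)-1-[3-methoxy-4-(TIPS-oxy)phenyl]propan-1-one | COc1cc(C(=O)[C@H](CO[Si](C)(C)C(C)(C)C)Oc2ccc(I)cc2OC)ccc1O[Si](C(C)C)(C(C)C)C(C)C | intermediate
34 | (1R,2S)-3-(TBS-oxy)-2-(4-iodo-2-methoxyphenoxy)-1-[3-methoxy-4-(TIPS-oxy)phenyl]propan-1-ol | COc1cc([C@@H](O)[C@H](CO[Si](C)(C)C(C)(C)C)Oc2ccc(I)cc2OC)ccc1O[Si](C(C)C)(C(C)C)C(C)C | intermediate
35 | 4-iodo-2-methoxy-1-{[(1R,2S)-1,3-bis(TBS-oxy)-1-[3-methoxy-4-(TIPS-oxy)phenyl]propan-2-yl]oxy}benzene (ArAB–I) | COc1cc([C@@H](O[Si](C)(C)C(C)(C)C)[C@H](CO[Si](C)(C)C(C)(C)C)Oc2ccc(I)cc2OC)ccc1O[Si](C(C)C)(C(C)C)C(C)C | intermediate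
36 | ArAB–MgCl, the arylmagnesium chloride from 35 | COc1cc([C@@H](O[Si](C)(C)C(C)(C)C)[C@H](CO[Si](C)(C)C(C)(C)C)Oc2ccc([Mg]Cl)cc2OC)ccc1O[Si](C(C)C)(C(C)C)C(C)C | intermediate (not isolated)
37 | (R)-3-(TBS-oxy)-2-(4-iodo-2,6-dimethoxyphenoxy)-1-(ArAB)propan-1-one | COc1cc([C@@H](O[Si](C)(C)C(C)(C)C)[C@H](CO[Si](C)(C)C(C)(C)C)Oc2ccc(C(=O)[C@@H](CO[Si](C)(C)C(C)(C)C)Oc3c(OC)cc(I)cc3OC)cc2OC)ccc1O[Si](C(C)C)(C(C)C)C(C)C | intermediate
38 | (1S,2R)-3-(TBS-oxy)-2-(4-iodo-2,6-dimethoxyphenoxy)-1-(ArAB)propan-1-ol | COc1cc([C@@H](O[Si](C)(C)C(C)(C)C)[C@H](CO[Si](C)(C)C(C)(C)C)Oc2ccc([C@H](O)[C@@H](CO[Si](C)(C)C(C)(C)C)Oc3c(OC)cc(I)cc3OC)cc2OC)ccc1O[Si](C(C)C)(C(C)C)C(C)C | intermediate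
39 | {(R)-(ArDE)[(3S)-2,3-dihydrofuran-3-yl]methoxy}methyl radical | C1=C[C@@H](CO1)[C@@H](O[CH2])c1cc(OC)c(O[C@H](CO[Si](C)(C)C(C)(C)C)[C@@H](O[Si](C)(C)C(C)(C)C)c2ccc(O[Si](C(C)C)(C(C)C)C(C)C)c(OC)c2)c(OC)c1 | intermediate (not isolated)
40 | (1R,5S,6R)-6-(ArDE)-3,7-dioxabicyclo[3.3.0]octan-2-yl radical | [CH]1OC[C@@H]2[C@H]1CO[C@H]2c1cc(OC)c(O[C@H](CO[Si](C)(C)C(C)(C)C)[C@@H](O[Si](C)(C)C(C)(C)C)c2ccc(O[Si](C(C)C)(C(C)C)C(C)C)c(OC)c2)c(OC)c1 | intermediate (not isolated)
41 | hepta-silylated target: TBS on O7 and O9 of units A and E and on O9 of unit B, TIPS on both phenols, O7 of unit B free | COc1cc([C@@H](O[Si](C)(C)C(C)(C)C)[C@H](CO[Si](C)(C)C(C)(C)C)Oc2ccc([C@H](O)[C@@H](CO[Si](C)(C)C(C)(C)C)Oc3c(OC)cc([C@@H]4OC[C@@H]5[C@H]4CO[C@H]5c4cc(OC)c(O[C@H](CO[Si](C)(C)C(C)(C)C)[C@@H](O[Si](C)(C)C(C)(C)C)c5ccc(O[Si](C(C)C)(C(C)C)C(C)C)c(OC)c5)c(OC)c4)cc3OC)cc2OC)ccc1O[Si](C(C)C)(C(C)C)C(C)C | intermediate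
42 | CNP0316493.2: (1S,2R,5S,6R)-2,6-diaryl-3,7-dioxabicyclo[3.3.0]octane; the 3,5-dimethoxyphenyl at C2 carries on O4 the C8 of (7S,8R)-guaiacylglycerol unit B, whose phenol oxygen carries the C8 of (7R,8S)-guaiacylglycerol unit A; the 3,5-dimethoxyphenyl at C6 carries on O4 the C8 of (7S,8R)-guaiacylglycerol unit E | COc1cc([C@@H](O)[C@H](CO)Oc2ccc([C@H](O)[C@@H](CO)Oc3c(OC)cc([C@@H]4OC[C@@H]5[C@H]4CO[C@H]5c4cc(OC)c(O[C@H](CO)[C@@H](O)c5ccc(O)c(OC)c5)c(OC)c4)cc3OC)cc2OC)ccc1O | target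

**Step count and risks**

Total step count: 27. Longest linear sequence: 15 steps (steps 2, 3, 4, 7, 8, 9, 10, 12, 13, 14, 15, 16, 17, 26, 27).

The three steps most likely to fail:

Step 26 (proposed new method). The alkoxymethyl radical may be captured by nickel before it closes the ring, giving a simple benzyl-type ether. The C2 radical or its alkylnickel may be reduced or lose a β-hydride instead of coupling. Oxidative addition of the electron-rich aryl iodide may be too slow, so that the redox-active ester is consumed unproductively. The fallback sets out from 27 and 38 and returns at 41; it separates ring closure from arylation using known reaction types. Light-driven decarboxylative borylation of 27 with bis(catecholato)diboron in DMAc is a metal-free radical chain; the only competitor of the 5-exo closure is the slower bimolecular borylation of 39, which dilution should keep down. It should give 2-[(1S,2S,5S,6R)-6-(ArDE)-3,7-dioxabicyclo[3.3.0]octan-2-yl]-1,3,2-benzodioxaborole F1, with boron on the convex face. KHF2 in MeOH/H2O converts it into potassium [(1S,2S,5S,6R)-6-(ArDE)-3,7-dioxabicyclo[3.3.0]octan-2-yl]trifluoroborate F2. Photoredox/nickel dual-catalytic cross-coupling of this α-alkoxyalkyl trifluoroborate with 38 (Ir[dF(CF3)ppy]2(bpy)PF6, NiCl2·dme, 4,4'-di-tert-butyl-2,2'-bipyridine, K2HPO4, dioxane, blue light) then gives 41, the aryl group again entering on the convex face.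

Step 13. Cyclopropanation of the terminal alkene or attack of the carbenoid on the electron-rich arenes may compete with O–H insertion, and carbene dimerization may leave the hindered alcohol unreacted. The fallback sets out from 19 and returns at 21, replacing steps 13 and 14 by a protecting-group sequence. NaBH4 in THF/H2O removes the auxiliary first and gives (1R,2S)-1-(ArDE)-2-(prop-2-en-1-yl)propane-1,3-diol F3. 4,4'-Dimethoxytrityl chloride in pyridine protects only the primary hydroxyl, giving (1R,2S)-1-(ArDE)-2-{[bis(4-methoxyphenyl)(phenyl)methoxy]methyl}pent-4-en-1-ol F4. Williamson alkylation of the secondary alkoxide (NaH, ethyl bromoacetate, Bu4NI, THF, 0 °C) gives ethyl 2-{[(1R,2S)-1-(ArDE)-2-{[bis(4-methoxyphenyl)(phenyl)methoxy]methyl}pent-4-en-1-yl]oxy}acetate F5. Dichloroacetic acid (3 % in wet CH2Cl2, 0 °C) then removes the trityl group and gives 21.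

Step 8 (the same risk recurs in steps 22 and 25). Facial selectivity may be poor if chelation between the ketone and the aryloxy oxygen is weak, and the α-aryloxy ketone may epimerize at C8 before it is reduced. The fallback sets out from 5 and returns at 11; it sets the carbinol centre by C–C bond formation under Felkin–Anh control instead of by ketone reduction. iBu2AlH (toluene, −78 °C) reduces the ester to (R)-3-(TBS-oxy)-2-(4-iodo-2,6-dimethoxyphenoxy)propanal F6. The non-chelating [3-methoxy-4-(TIPS-oxy)phenyl]titanium triisopropoxide F7, made from Grignard reagent 9 and ClTi(OiPr)3, should add anti to the aryloxy group and give the same erythro alcohol 11. The same change applies to ester 31 on the way to 34.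

Further compounds

F1 | step 26 | 2-[(1S,2S,5S,6R)-6-(ArDE)-3,7-dioxabicyclo[3.3.0]octan-2-yl]-1,3,2-benzodioxaborole | c1ccc2OB(Oc2c1)[C@@H]1OC[C@@H]2[C@H]1CO[C@H]2c1cc(OC)c(O[C@H](CO[Si](C)(C)C(C)(C)C)[C@@H](O[Si](C)(C)C(C)(C)C)c2ccc(O[Si](C(C)C)(C(C)C)C(C)C)c(OC)c2)c(OC)c1
F2 | step 26 | potassium [(1S,2S,5S,6R)-6-(ArDE)-3,7-dioxabicyclo[3.3.0]octan-2-yl]trifluoroborate | [K+].F[B-](F)(F)[C@@H]1OC[C@@H]2[C@H]1CO[C@H]2c1cc(OC)c(O[C@H](CO[Si](C)(C)C(C)(C)C)[C@@H](O[Si](C)(C)C(C)(C)C)c2ccc(O[Si](C(C)C)(C(C)C)C(C)C)c(OC)c2)c(OC)c1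
F3 | step 13 | (1R,2S)-1-(ArDE)-2-(prop-2-en-1-yl)propane-1,3-diol | C=CC[C@@H](CO)[C@@H](O)c1cc(OC)c(O[C@H](CO[Si](C)(C)C(C)(C)C)[C@@H](O[Si](C)(C)C(C)(C)C)c2ccc(O[Si](C(C)C)(C(C)C)C(C)C)c(OC)c2)c(OC)c1
F4 | step 13 | (1R,2S)-1-(ArDE)-2-{[bis(4-methoxyphenyl)(phenyl)methoxy]methyl}pent-4-en-1-ol | C=CC[C@@H](COC(c1ccccc1)(c1ccc(OC)cc1)c1ccc(OC)cc1)[C@@H](O)c1cc(OC)c(O[C@H](CO[Si](C)(C)C(C)(C)C)[C@@H](O[Si](C)(C)C(C)(C)C)c2ccc(O[Si](C(C)C)(C(C)C)C(C)C)c(OC)c2)c(OC)c1
F5 | step 13 | ethyl 2-{[(1R,2S)-1-(ArDE)-2-{[bis(4-methoxyphenyl)(phenyl)methoxy]methyl}pent-4-en-1-yl]oxy}acetate | C=CC[C@@H](COC(c1ccccc1)(c1ccc(OC)cc1)c1ccc(OC)cc1)[C@@H](OCC(=O)OCC)c1cc(OC)c(O[C@H](CO[Si](C)(C)C(C)(C)C)[C@@H](O[Si](C)(C)C(C)(C)C)c2ccc(O[Si](C(C)C)(C(C)C)C(C)C)c(OC)c2)c(OC)c1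
F6 | step 8 | (R)-3-(TBS-oxy)-2-(4-iodo-2,6-dimethoxyphenoxy)propanal | COc1cc(I)cc(OC)c1O[C@H](CO[Si](C)(C)C(C)(C)C)C=O
F7 | step 8 | [3-methoxy-4-(TIPS-oxy)phenyl]titanium triisopropoxide | COc1cc([Ti](OC(C)C)(OC(C)C)OC(C)C)ccc1O[Si](C(C)C)(C(C)C)C(C)C
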